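**Plan** (daucane numbering: C1 = ring-fusion carbon bearing CH3, C2/C3 = cyclopentane CH2 groups, C4 = isopropyl carbinol carbon, C5 = ring-fusion CH, C6 = ester-bearing carbon, C7–C10 = rest of the seven-membered ring, CH3 on C8; β = face of the C1 methyl)
1. Retrosynthesis: cut the C6 ester and the 8,9-epoxide (back to 20), then C1–C2 and C3–C4 of the cyclopentane together, then C8=C9 (ring-closing metathesis), then C5–C6 (aldol).
2. Forward: an aldol joins a dienyl isopropyl ketone and 3-methylbut-3-enal, metathesis closes the seven-membered ring, and a [3+2] radical-polar crossover annulation with phenyl vinyl sulfone builds the five-membered ring on it.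
3. Enabling feature: in cycloheptene 12 the exocyclic methylene on ring carbon C1 (latent tertiary radical) and the isobutyryl carbonyl C4 on the neighbouring ring carbon C5 form a 1,3 radical/electrophile pair that a two-carbon radical acceptor can bridge.
4. Stereochemistry: C5 from a reagent-controlled boron aldol; C1 and C4 from C5 (helped by the cis C6 silyloxy group) in the annulation; C6 is then reset by oxidation and C4-hydroxyl-directed reduction; C8/C9 from C6-hydroxyl-directed epoxidation.

Key step: step 7

Assumption: the (−)-antipode of Ipc2BOTf (from (+)-α-pinene) is taken to deliver the (4S,5R) aldol 10; if the sense of induction is the reverse, the (+)-antipode is used and nothing else changes.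

**Step 1**
Reactants: 1 3-chloro-2-(chloromethyl)prop-1-ene; 2 vinylmagnesium bromide
Product: 3 2-(chloromethyl)penta-1,4-diene
Conditions: CuI (5 mol %), THF, −30 to 0 °C, 1 in threefold excess
Reagents that add atoms: none
Why: Copper-catalysed allylic substitution by the vinyl Grignard reagent, in which SN2 and SN2' attack give the same product on this symmetrical bis-allylic chloride and the excess of 1 should suppress double substitution.

**Step 2**
Reactants: 3 2-(chloromethyl)penta-1,4-diene; 4 N-methoxy-N-methylisobutyramide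
Product: 6 2-methyl-5-methylideneoct-7-en-3-one, via allylic Grignard reagent 5 (not isolated)
Conditions: Mg, THF, 0 °C; then 4, −78 to 0 °C; cold aq NH4Cl
Reagents that add atoms: none
Why: Weinreb ketone synthesis with an allylic Grignard reagent, where the chelated tetrahedral adduct should stop at the ketone and the cold neutral quench should keep the alkene out of conjugation.

**Step 3**
Reactants: 7 3-methylbut-3-en-1-ol
Product: 8 3-methylbut-3-enal
Conditions: Dess–Martin periodinane, NaHCO3, CH2Cl2, 0 °C; filtered solution used directly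
Reagents that add atoms: none
Why: Dess–Martin oxidation of a primary alcohol under buffered conditions, which should not isomerise the β,γ-unsaturated aldehyde.

**Step 4**
Reactants: 6 2-methyl-5-methylideneoct-7-en-3-one; 8 3-methylbut-3-enal
Product: 10 (4S,5R)-5-hydroxy-2,7-dimethyl-4-(penta-1,4-dien-2-yl)oct-7-en-3-one, via Z enol diisopinocampheylborinate 9 (not isolated)
Conditions: (−)-Ipc2BOTf, i-Pr2NEt, CH2Cl2, −78 °C; 8, −78 to −20 °C; H2O2, pH 7 buffer, MeOH, 0 °C
Reagents that add atoms: none
Why: Diisopinocampheylboron-mediated aldol reaction, in which the triflate reagent should enolise the doubly activated CH2 to the Z enol borinate, the chair transition state should give the syn aldol through the α-carbon, and the isopinocampheyl ligands should select the enolate face that sets C5 (C4 of 10).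

**Step 5**
Reactants: 10 (4S,5R)-5-hydroxy-2,7-dimethyl-4-(penta-1,4-dien-2-yl)oct-7-en-3-one
Product: 11 (4S,5R)-5-[(tert-butyldimethylsilyl)oxy]-2,7-dimethyl-4-(penta-1,4-dien-2-yl)oct-7-en-3-one
Conditions: TBSOTf, 2,6-lutidine, CH2Cl2, −78 °C
Reagents that add atoms: tert-butyldimethylsilyl trifluoromethanesulfonate, CC(C)(C)[Si](C)(C)OS(=O)(=O)C(F)(F)F
Why: Silylation of the secondary alcohol under cold, weakly basic conditions, which should avoid retro-aldol cleavage and epimerisation of the acidic C5 hydrogen.

**Step 6**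
Reactants: 11 (4S,5R)-5-[(tert-butyldimethylsilyl)oxy]-2,7-dimethyl-4-(penta-1,4-dien-2-yl)oct-7-en-3-one
Product: 12 1-[(1S,2R)-2-[(tert-butyldimethylsilyl)oxy]-4-methyl-7-methylidenecyclohept-4-en-1-yl]-2-methylpropan-1-one
Conditions: second-generation Grubbs catalyst RuCl2(=CHPh)(PCy3)(H2IMes) (5 mol %), 1,4-benzoquinone (10 mol %), CH2Cl2 (5 mM), 40 °C
Reagents that add atoms: none
Why: Ring-closing metathesis between the allyl and methallyl termini should give the trisubstituted cycloheptene, while the third alkene could only close a tetrasubstituted cyclopentene and should remain as the exocyclic methylene.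

**Step 7**
Reactants: 12 1-[(1S,2R)-2-[(tert-butyldimethylsilyl)oxy]-4-methyl-7-methylidenecyclohept-4-en-1-yl]-2-methylpropan-1-one; 13 phenyl vinyl sulfone
Product: 16 6β-[(tert-butyldimethylsilyl)oxy]-3-(phenylsulfonyl)dauc-8-en-4β-ol (1β-methyl 5α-H trans-fused; C3 epimers), via tertiary C1 radical 14 (not isolated), via sulfonyl-stabilised carbanion 15 (not isolated)
Conditions: Fe(acac)3 (30 mol %), PhSi(Oi-Pr)H2 (2.5 equiv), 13 (3 equiv), THF, 0 °C to rt; aq NH4Cl
Reagents that add atoms: none
Why: Proposed new method: an iron hydride formed from Fe(acac)3 and the silane transfers a hydrogen atom to the exocyclic CH2 of 12, the tertiary C1 radical 14 adds to the CH2 terminus of phenyl vinyl sulfone (C1–C2 bond), divalent iron reduces the electrophilic α-sulfonyl radical to carbanion 15, and 15 adds to the C4 ketone (C3–C4 bond) before it is protonated in the aprotic medium. The closest known reaction types are the iron hydride reductive olefin coupling with vinyl sulfones and the hydrogen-atom-transfer-initiated conjugate addition–aldol annulation that builds cyclohexanols from alkenyl aldehydes and enones; here the same radical-polar crossover is asked to close a five-membered ring onto a ketone with a sulfonyl-stabilised carbanion. The only ring closed is the cyclopentane, in the 5-exo-trig mode (carbanion C3 onto the C4 carbonyl); the radical step is intermolecular. C1 is set because the acceptor should approach the cycloheptyl radical from the α-face, the isobutyryl group at C5 and the silyloxy group at C6 both lying on the β-face, which makes the ring fusion trans; C4 is set because the isopropyl group should turn away from the angular methyl and from C6 in the cyclisation, leaving the alkoxide oxygen on the β-face; C3 forms as a mixture and is erased in step 8. The step needs hydrogen atom transfer to the 1,1-disubstituted exocyclic alkene rather than to the trisubstituted ring alkene, which the unhindered terminal CH2 should secure, and carbonyl addition rather than quenching of 15, which the absence of a protic cosolvent and the five-membered transition state should secure.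

**Step 8**
Reactants: 16 6β-[(tert-butyldimethylsilyl)oxy]-3-(phenylsulfonyl)dauc-8-en-4β-ol
Product: 17 6β-[(tert-butyldimethylsilyl)oxy]dauc-8-en-4β-ol
Conditions: Na(Hg) (5 % Na), Na2HPO4, MeOH–THF, −20 °C
Reagents that add atoms: none
Why: Reductive desulfonylation by single-electron cleavage of the C–S bond, where the free tertiary hydroxyl is a poor leaving group so that Julia-type elimination should not compete, and the uncontrolled C3 centre disappears.

**Step 9**
Reactants: 17 6β-[(tert-butyldimethylsilyl)oxy]dauc-8-en-4β-ol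
Product: 18 dauc-8-ene-4β,6β-diol
Conditions: TBAF, THF, 40 °C
Reagents that add atoms: none
Why: Fluoride-induced cleavage of the silyl ether, which should leave the tertiary alcohol and the alkene untouched.

**Step 10**
Reactants: 18 dauc-8-ene-4β,6β-diol
Product: 19 4β-hydroxydauc-8-en-6-one
Conditions: Dess–Martin periodinane, NaHCO3, CH2Cl2, 0 °C; crude product used at once
Reagents that add atoms: none
Why: Dess–Martin oxidation takes only the secondary C6 alcohol, and the buffered, short handling should keep the now acidic C5 hydrogen from epimerising.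

**Step 11**
Reactants: 19 4β-hydroxydauc-8-en-6-one
Product: 20 dauc-8-ene-4β,6α-diol
Conditions: Me4NBH(OAc)3, AcOH–MeCN, −30 °C
Reagents that add atoms: none
Why: Hydroxyl-directed (Evans–Saksena) reduction, in which the C4 oxygen should bind the triacetoxyborohydride and deliver hydride intramolecularly to the β-face of the C6 carbonyl, so that the new hydroxyl is α.

**Step 12**
Reactants: 20 dauc-8-ene-4β,6α-diol
Product: 21 8α,9α-epoxydaucane-4β,6α-diol
Conditions: VO(acac)2 (5 mol %), t-BuOOH, PhMe, 0 °C to rt
Reagents that add atoms: tert-butyl hydroperoxide, CC(C)(C)OO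
Why: Vanadium-catalysed homoallylic-alcohol-directed epoxidation should deliver oxygen syn to the C6 hydroxyl, onto the α-face, which is also the face remote from the angular methyl.

**Step 13**
Reactants: 21 8α,9α-epoxydaucane-4β,6α-diol; 22 4-[(tert-butyldimethylsilyl)oxy]benzoic acid
Product: 23 8α,9α-epoxy-4β-hydroxydaucan-6α-yl 4-[(tert-butyldimethylsilyl)oxy]benzoate
Conditions: EDC·HCl, DMAP, CH2Cl2, rt
Reagents that add atoms: none
Why: Steglich esterification should acylate only the secondary C6 hydroxyl, the tertiary C4 hydroxyl being unreactive and the non-acidic medium sparing the epoxide.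

**Step 14**
Reactants: 23 8α,9α-epoxy-4β-hydroxydaucan-6α-yl 4-[(tert-butyldimethylsilyl)oxy]benzoate
Product: 24 target
Conditions: TBAF, AcOH, THF, 0 °C
Reagents that add atoms: none
Why: Buffered fluoride cleaves the aryl silyl ether rapidly, while the ester, the epoxide and the tertiary alcohol should survive.

**Compound list**
1 | 3-chloro-2-(chloromethyl)prop-1-ene | C=C(CCl)CCl | starting material
2 | vinylmagnesium bromide | C=C[Mg]Br | starting material
3 | 2-(chloromethyl)penta-1,4-diene | C=CCC(=C)CCl | intermediate
4 | N-methoxy-N-methylisobutyramide | CC(C)C(=O)N(C)OC | starting material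
5 | (2-methylidenepent-4-en-1-yl)magnesium chloride | C=CCC(=C)C[Mg]Cl | intermediate (not isolated)
6 | 2-methyl-5-methylideneoct-7-en-3-one | CC(C)C(=O)CC(=C)CC=C | intermediate
7 | 3-methylbut-3-en-1-ol | CC(=C)CCO | starting material
8 | 3-methylbut-3-enal | CC(=C)CC=O | intermediate
9 | Z enol diisopinocampheylborinate of 6 | CC(C)/C(OB([C@@H]1C[C@@H]2C[C@H]([C@H]1C)C2(C)C)[C@@H]1C[C@@H]2C[C@H]([C@H]1C)C2(C)C)=C/C(=C)CC=C | intermediate (not isolated)
10 | (4S,5R)-5-hydroxy-2,7-dimethyl-4-(penta-1,4-dien-2-yl)oct-7-en-3-one | CC(C)C(=O)[C@@H](C(=C)CC=C)[C@H](O)CC(C)=C | intermediate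
11 | (4S,5R)-5-[(tert-butyldimethylsilyl)oxy]-2,7-dimethyl-4-(penta-1,4-dien-2-yl)oct-7-en-3-one | CC(C)C(=O)[C@@H](C(=C)CC=C)[C@H](O[Si](C)(C)C(C)(C)C)CC(C)=C | intermediate
12 | 1-[(1S,2R)-2-[(tert-butyldimethylsilyl)oxy]-4-methyl-7-methylidenecyclohept-4-en-1-yl]-2-methylpropan-1-one | CC(C)C(=O)[C@H]1C(=C)CC=C(C)C[C@H]1O[Si](C)(C)C(C)(C)C | intermediate
13 | phenyl vinyl sulfone | C=CS(=O)(=O)c1ccccc1 | starting material
14 | tertiary C1 radical from 12 (exocyclic CH2 now CH3) | CC(C)C(=O)[C@H]1[C](C)CC=C(C)C[C@H]1O[Si](C)(C)C(C)(C)C | intermediate (not isolated)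
15 | α-sulfonyl carbanion after addition of 14 to 13 (C1 quaternary, β-methyl, α-CH2–CH(−)SO2Ph) | CC(C)C(=O)[C@H]1[C@](C)(C[CH-]S(=O)(=O)c2ccccc2)CC=C(C)C[C@H]1O[Si](C)(C)C(C)(C)C | intermediate (not isolated)
16 | 6β-[(tert-butyldimethylsilyl)oxy]-3-(phenylsulfonyl)dauc-8-en-4β-ol (1β-methyl, 4α-isopropyl, 5α-H, C3 epimers) | CC(C)[C@]1(O)C(S(=O)(=O)c3ccccc3)C[C@]2(C)CC=C(C)C[C@@H](O[Si](C)(C)C(C)(C)C)[C@H]21 | intermediate
17 | (1R,4R,5S,6R)-6-[(tert-butyldimethylsilyl)oxy]dauc-8-en-4-ol (4β-OH, 6β-OSi) | CC(C)[C@]1(O)CC[C@]2(C)CC=C(C)C[C@@H](O[Si](C)(C)C(C)(C)C)[C@H]21 | intermediate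
18 | (1R,4R,5S,6R)-dauc-8-ene-4,6-diol (4β,6β) | CC(C)[C@]1(O)CC[C@]2(C)CC=C(C)C[C@@H](O)[C@H]21 | intermediate
19 | 4β-hydroxydauc-8-en-6-one (1β-methyl, 5α-H) | CC(C)[C@]1(O)CC[C@]2(C)CC=C(C)CC(=O)[C@H]21 | intermediate
20 | (1R,4R,5S,6S)-dauc-8-ene-4,6-diol (4β,6α) | CC(C)[C@]1(O)CC[C@]2(C)CC=C(C)C[C@H](O)[C@H]21 | intermediate
21 | (1R,4R,5S,6S,8R,9S)-8,9-epoxydaucane-4,6-diol (8α,9α-epoxide) | CC(C)[C@]1(O)CC[C@]2(C)C[C@@H]3O[C@]3(C)C[C@H](O)[C@H]21 | intermediate
22 | 4-[(tert-butyldimethylsilyl)oxy]benzoic acid | CC(C)(C)[Si](C)(C)Oc1ccc(cc1)C(=O)O | starting material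
23 | 8α,9α-epoxy-4β-hydroxydaucan-6α-yl 4-[(tert-butyldimethylsilyl)oxy]benzoate | CC(C)[C@]1(O)CC[C@]2(C)C[C@@H]3O[C@]3(C)C[C@H](OC(=O)c3ccc(O[Si](C)(C)C(C)(C)C)cc3)[C@H]21 | intermediate
24 | (1R,4R,5S,6S,8R,9S)-8,9-epoxy-4-hydroxydaucan-6-yl 4-hydroxybenzoate | CC(C)[C@]1(O)CC[C@]2(C)C[C@@H]3O[C@]3(C)C[C@H](OC(=O)c3ccc(O)cc3)[C@H]21 | target

**Step count and risks**
Total steps: 14. Longest linear sequence: 13 steps (steps 1, 2 and 4 to 14; step 3 is a one-step branch).

Steps most likely to fail:

Step 7. The α-sulfonyl radical or carbanion may be intercepted by hydrogen transfer before it adds to the ketone, so that only the open-chain hydroalkylation occurs. The fallback sets out from 12 and returns at 16. The iron hydride reductive olefin coupling of 12 with 13 is run under its usual protic conditions (Fe(acac)3, PhSiH3, EtOH–ethylene glycol, 60 °C) and should give the open-chain keto sulfone, 12 carrying at C1 a β-methyl and an α-2-(phenylsulfonyl)ethyl group, F1. Deprotonation α to the sulfone (LDA, THF, −78 °C), where the hindered ketone α-positions should react more slowly, then lets the lithiated sulfone add to the ketone in a separate polar ring closure to give 16.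

Step 4. The isopinocampheyl ligands may discriminate poorly between the enolate faces of this unusual dienyl ketone, or the β,γ-unsaturated partners may drift into conjugation. The fallback sets out from 3 and returns at 11, with the absolute configuration taken from a covalently bound auxiliary. The Grignard reagent from 3 is carboxylated (CO2) to 3-methylidenehex-5-enoic acid F2. F2 is coupled through its pivaloyl mixed anhydride with lithiated (S)-4-benzyl-1,3-oxazolidin-2-one to the imide (S)-4-benzyl-3-(3-methylidenehex-5-enoyl)-1,3-oxazolidin-2-one F3. An Evans syn-aldol reaction with 8 (n-Bu2BOTf, Et3N, CH2Cl2, −78 °C) should give the syn adduct F4. Transamination (AlMe3, MeONHMe·HCl) gives the hydroxy Weinreb amide F5, and silylation (TBSOTf, 2,6-lutidine) gives the silyl ether F6. Addition of the weakly basic isopropylcerium reagent (i-PrMgCl, CeCl3, THF, −78 °C) then gives 11.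

Step 11. The β-hydroxy ketone 19 may epimerise at C5, or hydride may be delivered to the α-face, so that the 6α-alcohol is not obtained cleanly. The fallback sets out from 18 and returns at 23 without passing through the ketone. A Mitsunobu esterification of 18 with 22 (PPh3, DIAD, PhMe, 0 °C to rt) should invert C6 and install the ester in one operation, giving 4β-hydroxydauc-8-en-6α-yl 4-[(tert-butyldimethylsilyl)oxy]benzoate F7. Epoxidation with mCPBA (NaHCO3, CH2Cl2, 0 °C), expected from the α-face away from the angular methyl, then gives 23.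

**Further compounds**
F1 | step 7 | open-chain keto sulfone, 1-[2-[(tert-butyldimethylsilyl)oxy]-4,7-dimethyl-7-[2-(phenylsulfonyl)ethyl]cyclohept-4-en-1-yl]-2-methylpropan-1-one (configuration as in 16) | CC(C)C(=O)[C@H]1[C@](C)(CCS(=O)(=O)c2ccccc2)CC=C(C)C[C@H]1O[Si](C)(C)C(C)(C)C
F2 | step 4 | 3-methylidenehex-5-enoic acid | C=CCC(=C)CC(=O)O
F3 | step 4 | (S)-4-benzyl-3-(3-methylidenehex-5-enoyl)-1,3-oxazolidin-2-one | C=CCC(=C)CC(=O)N1[C@@H](Cc2ccccc2)COC1=O
F4 | step 4 | syn-aldol imide, (S)-4-benzyl-3-[(2S,3R)-3-hydroxy-5-methyl-2-(penta-1,4-dien-2-yl)hex-5-enoyl]-1,3-oxazolidin-2-one | C=CCC(=C)[C@H](C(=O)N1[C@@H](Cc2ccccc2)COC1=O)[C@H](O)CC(C)=C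
F5 | step 4 | (2S,3R)-3-hydroxy-N-methoxy-N,5-dimethyl-2-(penta-1,4-dien-2-yl)hex-5-enamide | C=CCC(=C)[C@H](C(=O)N(C)OC)[C@H](O)CC(C)=C
F6 | step 4 | (2S,3R)-3-[(tert-butyldimethylsilyl)oxy]-N-methoxy-N,5-dimethyl-2-(penta-1,4-dien-2-yl)hex-5-enamide | C=CCC(=C)[C@H](C(=O)N(C)OC)[C@H](O[Si](C)(C)C(C)(C)C)CC(C)=C
F7 | step 11 | 4β-hydroxydauc-8-en-6α-yl 4-[(tert-butyldimethylsilyl)oxy]benzoate | CC(C)[C@]1(O)CC[C@]2(C)CC=C(C)C[C@H](OC(=O)c3ccc(O[Si](C)(C)C(C)(C)C)cc3)[C@H]21
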